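**Plan**

1. Retrosynthesis: the tetramic acid is opened at its C3–C4 bond (Lacey–Dieckmann), the macrocycle at the N–C(O) bond of the resulting β-ketoamide (acylketene trapping), and the Z-enamide and E-enone C=C bonds by two Horner–Wadsworth–Emmons reactions, leaving an L-ornithine piece and a tricyclic core that carries CHO and CH2C(O)SEt.
2. Enabling feature: in the inner cyclopentane (ring C) the carbon carrying the enoyl chain (Ca) is α to that chain's first carbon, and the neighbouring carbon carrying the CH2–CH=CH–C(O)N chain (Cb) is β to the carbon two atoms out. With both chain carbons at the acyl level, Ca–Cb is the bond of a 1,5-dicarbonyl (Michael) retron whose two arms sit cis on the cyclohexene (ring B).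
3. Cutting Ca–Cb leaves a trans-hydrindene (rings A and B) with an enal arm and a thioacrylate arm, the endo adduct of an intramolecular Diels–Alder reaction of an acyclic tetraenal; the acetyl group travels as a dioxolane.
4. Forward order: acyclic chain → rings A and B in one cycloaddition → ring C by a hydride-triggered Michael closure → two side-chain olefinations → 17-membered lactam → tetramic acid (16-membered ring) → deprotection.
5. Stereochemistry: the methyl- and acetyl-bearing carbons come from one oxazolidinone auxiliary (conjugate allylation, enolate acylation); the four ring A/B carbons are relayed from them in the cycloaddition; Ca and Cb are relayed from ring B in the key step; the tetramic acid carbon is L-ornithine.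

Key step: step 14

Remark: the 3-acyltetramic acid is carried in the enol form written for the target, and (diphenoxyphosphoryl)acetic acid is taken to be a purchasable reagent.

**Route**

Step 1
Reactants: 1 (R)-4-benzyloxazolidin-2-one; 2 (E)-but-2-enoyl chloride
Product: 3 (R)-4-benzyl-3-[(E)-but-2-enoyl]oxazolidin-2-one
Conditions: n-BuLi, THF, −78 °C; then 2, −78 → 0 °C
Reagents that add atoms: none
Why: N-acylation of the lithiated oxazolidinone by the acid chloride gives the enoyl imide that carries the auxiliary for the next two stereocentres, no stereocentre being formed here.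

Step 2
Reactants: 3 enoyl imide; 4 allyltrimethylsilane
Product: 5 (R)-4-benzyl-3-[(R)-3-methylhex-5-enoyl]oxazolidin-2-one
Conditions: TiCl4, CH2Cl2, −78 °C; aq. NH4Cl
Reagents that add atoms: none
Why: Hosomi–Sakurai conjugate allylation of the TiCl4-chelated s-cis enoyl imide, in which the allylsilane should add to the β-carbon on the face away from the benzyl group of the auxiliary and so set the methyl-bearing centre as R.

Step 3
Reactants: 5 imide; 6 acetyl chloride
Product: 7 (R)-4-benzyl-3-[(2S,3R)-2-acetyl-3-methylhex-5-enoyl]oxazolidin-2-one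
Conditions: LiN(i-Pr)2, THF, −78 °C; then 6, −78 °C; aq. NH4Cl
Reagents that add atoms: none
Why: C-acylation of the chelated Z-lithium enolate of the imide by the acid chloride on the face away from the benzyl group should set the acetyl-bearing centre (2S), and the β-keto imide should resist epimerisation because allylic strain keeps its C–H bond out of alignment with the carbonyl π systems.

Step 4
Reactants: 7 β-keto imide
Product: 8 (R)-4-benzyl-3-[(2S,3R)-3-methyl-2-(2-methyl-1,3-dioxolan-2-yl)hex-5-enoyl]oxazolidin-2-one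
Conditions: Me3SiOCH2CH2OSiMe3, Me3SiOTf (cat.), CH2Cl2, −78 → −20 °C
Reagents that add atoms: 1,2-bis(trimethylsilyloxy)ethane, C[Si](C)(C)OCCO[Si](C)(C)C
Why: Ketalisation of the methyl ketone with the bis-silyl ether of ethylene glycol under silyl triflate catalysis at low temperature masks the acetyl group as a dioxolane without enolising the adjacent centre, the imide carbonyls being unreactive.

Step 5
Reactants: 8 ketal imide
Product: 9 (2R,3R)-3-methyl-2-(2-methyl-1,3-dioxolan-2-yl)hex-5-en-1-ol
Conditions: LiBH4, MeOH (1 equiv), THF, 0 °C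
Reagents that add atoms: none
Why: Reductive cleavage of the N-acyl oxazolidinone by borohydride gives the primary alcohol and returns auxiliary 1, with the ketal inert and the stereocentres untouched.

Step 6
Reactants: 9 alcohol
Product: 10 (2R,3R)-3-methyl-2-(2-methyl-1,3-dioxolan-2-yl)hex-5-enal
Conditions: Dess–Martin periodinane, NaHCO3, CH2Cl2, 0 °C → rt
Reagents that add atoms: none
Why: Dess–Martin oxidation of the primary alcohol under buffered, non-basic conditions should give the α-branched aldehyde without epimerisation.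

Step 7
Reactants: 10 aldehyde; 11 (triphenylphosphoranylidene)acetaldehyde
Product: 12 (2E,4R,5R)-5-methyl-4-(2-methyl-1,3-dioxolan-2-yl)octa-2,7-dienal
Conditions: toluene, 80 °C
Reagents that add atoms: none
Why: Wittig reaction with the stabilised formylmethylene ylide gives the E-enal by two-carbon homologation under neutral conditions that spare the α-centre.

Step 8
Reactants: 13 ethyl (E)-4-(diethoxyphosphoryl)but-2-enoate
Product: 14 (E)-4-(diethoxyphosphoryl)but-2-enoic acid
Conditions: LiOH, THF/H2O, 0 °C → rt; then 1 M HCl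
Reagents that add atoms: lithium hydroxide, [Li+].[OH-]
Why: Saponification of the carboxylic ester, which is much faster than attack at the diethyl phosphonate, gives the free acid.

Step 9
Reactants: 14 phosphono acid
Product: 15 S-ethyl (E)-4-(diethoxyphosphoryl)but-2-enethioate
Conditions: EtSH, N,N'-dicyclohexylcarbodiimide, DMAP (cat.), CH2Cl2, 0 °C
Reagents that add atoms: ethanethiol, CCS
Why: Carbodiimide (Steglich-type) thioesterification gives the S-ethyl thioester, chosen because a thioenoate is a better Michael acceptor than an ester and can later be reduced to the aldehyde under neutral conditions.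

Step 10
Reactants: 12 enal; 15 phosphonate thioester
Product: 16 S-ethyl (2E,4E,6E,8R,9R)-9-methyl-8-(2-methyl-1,3-dioxolan-2-yl)dodeca-2,4,6,11-tetraenethioate
Conditions: 15, LiN(SiMe3)2, THF, −78 °C; then 12, −78 → 0 °C
Reagents that add atoms: none
Why: Vinylogous Horner–Wadsworth–Emmons reaction of the lithiated phosphonate at its phosphorus-bearing carbon with the enal should give the all-E trienyl thioester, the E geometry following from reversible addition of the stabilised anion.

Step 11
Reactants: 16 trienyl thioester; 17 (E)-but-2-enal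
Product: 18 S-ethyl (2E,4E,6E,8R,9R,11E)-9-methyl-8-(2-methyl-1,3-dioxolan-2-yl)-13-oxotrideca-2,4,6,11-tetraenethioate
Conditions: Hoveyda–Grubbs second-generation catalyst, RuCl2(H2IMes)(=CH–C6H4-2-O-i-Pr) (5 mol %), 17 (5 equiv), CH2Cl2, rt
Reagents that add atoms: none
Why: Cross-metathesis of the terminal alkene, the only unhindered and non-conjugated olefin, with excess crotonaldehyde should give the thermodynamically preferred E-enal with loss of propene.

Step 12
Reactants: 18 tetraenal
Product: 19 trans-hydrindene aldehyde, S-ethyl (E)-3-[4-formyl-2-methyl-1-(2-methyl-1,3-dioxolan-2-yl)-2,3,3a,4,5,7a-hexahydro-1H-inden-5-yl]prop-2-enethioate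
Conditions: (2S,5S)-5-benzyl-2-tert-butyl-3-methylimidazolidin-4-one·CF3CO2H (20 mol %), MeCN/H2O 98:2, −20 → 5 °C
Reagents that add atoms: none
Why: Iminium-ion-catalysed intramolecular Diels–Alder reaction of the enal with the nearer diene of the triene through the endo transition state should build rings A and B and four stereocentres at once (trans ring fusion, formyl and thioacrylate arms cis), the diene face being chosen by the allylic dioxolanyl-bearing centre, which keeps its hydrogen eclipsed with the diene (allylic strain), and reinforced by the catalyst, which exposes the same enal face.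

Step 13
Reactants: 19 hydrindene aldehyde; 11 (triphenylphosphoranylidene)acetaldehyde
Product: 20 enal thioacrylate, S-ethyl (E)-3-[2-methyl-1-(2-methyl-1,3-dioxolan-2-yl)-4-[(E)-3-oxoprop-1-enyl]-2,3,3a,4,5,7a-hexahydro-1H-inden-5-yl]prop-2-enethioate
Conditions: toluene, 70 °C
Reagents that add atoms: none
Why: Wittig reaction of the equatorial, configurationally stable ring aldehyde with the formylmethylene ylide gives the E-enal arm next to the thioacrylate arm.

Step 14
Reactants: 20 enal thioacrylate
Product: 23 S-ethyl 2-[2-formyl-7-methyl-6-(2-methyl-1,3-dioxolan-2-yl)-1,2,3,3a,5a,6,7,8,8a,8b-decahydro-as-indacen-3-yl]ethanethioate, via iminium ion 21 (not isolated), via enamine 22 (not isolated)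
Conditions: (S)-2-[diphenyl(trimethylsilyloxy)methyl]pyrrolidine (20 mol %), PhCO2H (20 mol %), diethyl 2,6-dimethyl-1,4-dihydropyridine-3,5-dicarboxylate (Hantzsch ester, 1.2 equiv), toluene, rt → 40 °C
Reagents that add atoms: none
Why: The amine condenses with the enal to iminium ion 21, the Hantzsch ester transfers hydride to its β-carbon, and the resulting E-enamine 22 adds through its α-carbon to the β-carbon of the neighbouring thioacrylate, after which hydrolysis frees 23 and the catalyst. The closest known reaction type is the organocatalytic reductive Michael cyclisation of enal–enones (iminium–enamine cascade), together with amine-catalysed Michael cyclisations of formyl enoates; the thioenoate serves here as an enone-like acceptor. Ring C closes in the 5-exo-trig mode and is cis-fused to ring B because both arms stand on the same face of the cyclohexene. The acceptor carbon is controlled by the substrate: the thioacrylate should react through the rotamer that keeps its vinylic hydrogen, not the acyl chain, over ring B, so that the CH2C(O)SEt arm ends on the convex face, cis to the ring-fusion hydrogens. The formyl-bearing carbon is set trans to that arm by the chair-like closure of the E-enamine, with the (S)-catalyst shielding the opposite enamine face, and it can still equilibrate to this more stable trans arrangement because it is α to the aldehyde. The step needs hydride transfer to the enal only and C–C bond formation at one site only: only the enal forms an iminium ion, and the enamine carbon can reach only the thioacrylate β-carbon through a five-membered transition state, which leaves an aldehyde and a thioester as two separately addressable arms.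

Step 15
Reactants: 24 2,2,6-trimethyl-4H-1,3-dioxin-4-one
Product: 25 6-[(diethoxyphosphoryl)methyl]-2,2-dimethyl-4H-1,3-dioxin-4-one
Conditions: LiN(i-Pr)2 (2 equiv), THF, −78 °C; then ClP(O)(OEt)2
Reagents that add atoms: diethyl chlorophosphate, CCOP(=O)(Cl)OCC
Why: Deprotonation of the 6-methyl group to the extended enolate and C-phosphorylation at the exocyclic carbon gives the phosphonate, the second equivalent of base taking up the more acidic product.

Step 16
Reactants: 23 tricyclic aldehyde thioester; 25 dioxinone phosphonate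
Product: 26 S-ethyl 2-[2-[(E)-2-(2,2-dimethyl-4-oxo-4H-1,3-dioxin-6-yl)ethenyl]-7-methyl-6-(2-methyl-1,3-dioxolan-2-yl)-1,2,3,3a,5a,6,7,8,8a,8b-decahydro-as-indacen-3-yl]ethanethioate
Conditions: 25, LiN(SiMe3)2, THF, −78 °C; then 23, −78 → 0 °C
Reagents that add atoms: none
Why: Horner–Wadsworth–Emmons reaction of the dioxinone phosphonate with the ring aldehyde should give the E-dienyl dioxinone, a masked acylketene, while the thioester does not react with the stabilised anion and the aldehyde α-centre already holds its more stable trans arrangement.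

Step 17
Reactants: 26 dienyl dioxinone thioester
Product: 27 2-[2-[(E)-2-(2,2-dimethyl-4-oxo-4H-1,3-dioxin-6-yl)ethenyl]-7-methyl-6-(2-methyl-1,3-dioxolan-2-yl)-1,2,3,3a,5a,6,7,8,8a,8b-decahydro-as-indacen-3-yl]acetaldehyde
Conditions: Et3SiH, Pd on carbon (10 %), acetone, rt
Reagents that add atoms: none
Why: Fukuyama reduction, in which palladium inserts into the C–S bond and the silane delivers hydride, should give the aldehyde under neutral conditions that leave the dioxinone, the ketal and the alkenes untouched.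

Step 18
Reactants: 28 methyl N5-(tert-butoxycarbonyl)-L-ornithinate hydrochloride
Product: 29 methyl N5-(tert-butoxycarbonyl)-N2-(2,4-dimethoxybenzyl)-L-ornithinate
Conditions: 2,4-dimethoxybenzaldehyde, Et3N, NaBH(OAc)3, ClCH2CH2Cl, rt
Reagents that add atoms: 2,4-dimethoxybenzaldehyde, COc1ccc(C=O)c(OC)c1
Why: Reductive amination of the α-amino ester gives the N-(2,4-dimethoxybenzyl) amine without racemisation, the group later making the amide nitrogen tertiary for the Dieckmann closure.

Step 19
Reactants: 29 protected ornithinate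
Product: 30 methyl N2-(2,4-dimethoxybenzyl)-L-ornithinate dihydrochloride
Conditions: HCl (4 M in dioxane), 0 °C → rt
Reagents that add atoms: hydrogen chloride, Cl
Why: Acidolysis of the tert-butyl carbamate frees the δ-amine, the benzylic amine being protonated and stable under these conditions.

Step 20
Reactants: 30 diamine dihydrochloride; 31 (diphenoxyphosphoryl)acetic acid
Product: 32 methyl N2-(2,4-dimethoxybenzyl)-N5-[2-(diphenoxyphosphoryl)acetyl]-L-ornithinate
Conditions: EDC·HCl, HOBt, i-Pr2NEt, CH2Cl2, 0 °C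
Reagents that add atoms: none
Why: Carbodiimide amide coupling should acylate the unhindered primary δ-amine in preference to the hindered secondary α-amine and give the diaryl phosphonoacetamide.

Step 21
Reactants: 27 aldehyde; 32 phosphonoacetamide
Product: 33 Z-enamide, methyl N5-[(Z)-4-(tricyclic core)but-2-enoyl]-N2-(2,4-dimethoxybenzyl)-L-ornithinate carrying the E-dienyl dioxinone arm
Conditions: 32, NaH, THF, 0 °C; then 27, −78 → 0 °C
Reagents that add atoms: none
Why: Z-selective Horner–Wadsworth–Emmons olefination with a diaryl phosphonoacetamide, in which fast and irreversible elimination from the first-formed adduct (electron-poor aryloxy groups on phosphorus) should give the Z-enamide from the unbranched aldehyde.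

Step 22
Reactants: 33 Z-enamide
Product: 35 macrocyclic β-ketoamide (17-membered N-(2,4-dimethoxybenzyl) lactam), via acylketene 34 (not isolated)
Conditions: toluene (1 mM), 110 °C
Reagents that add atoms: none
Why: Thermal retro-[4+2] loss of acetone from the dioxinone gives acylketene 34, which at high dilution should be trapped by the secondary α-amine to close the 17-membered β-ketoamide lactam.

Step 23
Reactants: 35 macrocyclic β-ketoamide
Product: 36 N-(2,4-dimethoxybenzyl) dioxolane-protected target (3-acyltetramic acid in the 16-membered macrolactam)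
Conditions: KOt-Bu, t-BuOH/THF, rt; then 1 M HCl
Reagents that add atoms: none
Why: Lacey–Dieckmann condensation of the β-ketoamide methylene carbon onto the methyl ester forms the 3-acyltetramic acid and thereby the 16-membered ring, the tertiary amide favouring the cyclisation conformer and the ketal protecting the acetyl-bearing centre from base.

Step 24
Reactants: 36 protected macrolactam
Product: 37 target CNP0320820.1
Conditions: CF3CO2H/H2O 9:1, rt → 40 °C
Reagents that add atoms: water, O
Why: Aqueous acidolysis should cleave the N-(2,4-dimethoxybenzyl) group through its stabilised benzylic cation and hydrolyse the dioxolane to the acetyl group, giving the target without touching a stereocentre.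

**Compound list**

1 | (R)-4-benzyloxazolidin-2-one | O=C1N[C@H](Cc2ccccc2)CO1 | starting material
2 | (E)-but-2-enoyl chloride | C/C=C/C(Cl)=O | starting material
3 | (R)-4-benzyl-3-[(E)-but-2-enoyl]oxazolidin-2-one | C/C=C/C(=O)N1[C@H](Cc2ccccc2)COC1=O | intermediate
4 | allyltrimethylsilane | C=CC[Si](C)(C)C | starting material
5 | (R)-4-benzyl-3-[(R)-3-methylhex-5-enoyl]oxazolidin-2-one | C=CC[C@@H](C)CC(=O)N1[C@H](Cc2ccccc2)COC1=O | intermediate
6 | acetyl chloride | CC(Cl)=O | starting material
7 | (R)-4-benzyl-3-[(2S,3R)-2-acetyl-3-methylhex-5-enoyl]oxazolidin-2-one | CC(=O)[C@H]([C@H](C)CC=C)C(=O)N1[C@H](Cc2ccccc2)COC1=O | intermediate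
8 | (R)-4-benzyl-3-[(2S,3R)-3-methyl-2-(2-methyl-1,3-dioxolan-2-yl)hex-5-enoyl]oxazolidin-2-one | CC1(OCCO1)[C@H]([C@H](C)CC=C)C(=O)N2[C@H](Cc3ccccc3)COC2=O | intermediate
9 | (2R,3R)-3-methyl-2-(2-methyl-1,3-dioxolan-2-yl)hex-5-en-1-ol | CC1(OCCO1)[C@H]([C@H](C)CC=C)CO | intermediate
10 | (2R,3R)-3-methyl-2-(2-methyl-1,3-dioxolan-2-yl)hex-5-enal | CC1(OCCO1)[C@H]([C@H](C)CC=C)C=O | intermediate
11 | (triphenylphosphoranylidene)acetaldehyde | O=CC=P(c1ccccc1)(c1ccccc1)c1ccccc1 | starting material
12 | (2E,4R,5R)-5-methyl-4-(2-methyl-1,3-dioxolan-2-yl)octa-2,7-dienal | CC1(OCCO1)[C@H]([C@H](C)CC=C)/C=C/C=O | intermediate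
13 | ethyl (E)-4-(diethoxyphosphoryl)but-2-enoate (triethyl 4-phosphonocrotonate) | CCOC(=O)/C=C/CP(=O)(OCC)OCC | starting material
14 | (E)-4-(diethoxyphosphoryl)but-2-enoic acid | OC(=O)/C=C/CP(=O)(OCC)OCC | intermediate
15 | S-ethyl (E)-4-(diethoxyphosphoryl)but-2-enethioate | CCSC(=O)/C=C/CP(=O)(OCC)OCC | intermediate
16 | S-ethyl (2E,4E,6E,8R,9R)-9-methyl-8-(2-methyl-1,3-dioxolan-2-yl)dodeca-2,4,6,11-tetraenethioate | CC1(OCCO1)[C@H]([C@H](C)CC=C)/C=C/C=C/C=C/C(=O)SCC | intermediate
17 | (E)-but-2-enal (crotonaldehyde) | C/C=C/C=O | starting material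
18 | S-ethyl (2E,4E,6E,8R,9R,11E)-9-methyl-8-(2-methyl-1,3-dioxolan-2-yl)-13-oxotrideca-2,4,6,11-tetraenethioate | CC1(OCCO1)[C@H]([C@H](C)C/C=C/C=O)/C=C/C=C/C=C/C(=O)SCC | intermediate
19 | S-ethyl (E)-3-[4-formyl-2-methyl-1-(2-methyl-1,3-dioxolan-2-yl)-2,3,3a,4,5,7a-hexahydro-1H-inden-5-yl]prop-2-enethioate; trans-fused, H-1, H-2 and H-3a on one face, H-4, H-5 and H-7a on the other | CC1(OCCO1)[C@H]2[C@@H]3C=C[C@H](/C=C/C(=O)SCC)[C@H](C=O)[C@H]3C[C@H]2C | intermediate
20 | S-ethyl (E)-3-[2-methyl-1-(2-methyl-1,3-dioxolan-2-yl)-4-[(E)-3-oxoprop-1-enyl]-2,3,3a,4,5,7a-hexahydro-1H-inden-5-yl]prop-2-enethioate; ring configuration as in 19 | CC1(OCCO1)[C@H]2[C@@H]3C=C[C@H](/C=C/C(=O)SCC)[C@H](/C=C/C=O)[C@H]3C[C@H]2C | intermediate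
21 | iminium ion of 20 with (S)-2-[diphenyl(trimethylsilyloxy)methyl]pyrrolidine, benzoate salt | CC1(OCCO1)[C@H]2[C@@H]3C=C[C@H](/C=C/C(=O)SCC)[C@H](/C=C/C=[N+]4CCC[C@H]4C(O[Si](C)(C)C)(c4ccccc4)c4ccccc4)[C@H]3C[C@H]2C.[O-]C(=O)c1ccccc1 | intermediate (not isolated)
22 | E-enamine of the saturated aldehyde arm with the same amine | CC1(OCCO1)[C@H]2[C@@H]3C=C[C@H](/C=C/C(=O)SCC)[C@H](C/C=C/N4CCC[C@H]4C(O[Si](C)(C)C)(c4ccccc4)c4ccccc4)[C@H]3C[C@H]2C | intermediate (not isolated)
23 | S-ethyl 2-[2-formyl-7-methyl-6-(2-methyl-1,3-dioxolan-2-yl)-1,2,3,3a,5a,6,7,8,8a,8b-decahydro-as-indacen-3-yl]ethanethioate; H-3, H-6, H-7 and H-8a on one face, H-2, H-3a, H-5a and H-8b on the other | CC1(OCCO1)[C@H]2[C@@H]3C=C[C@@H]4[C@@H](CC(=O)SCC)[C@H](C=O)C[C@@H]4[C@H]3C[C@H]2C | intermediate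
24 | 2,2,6-trimethyl-4H-1,3-dioxin-4-one | CC1=CC(=O)OC(C)(C)O1 | starting material
25 | 6-[(diethoxyphosphoryl)methyl]-2,2-dimethyl-4H-1,3-dioxin-4-one | CCOP(=O)(CC1=CC(=O)OC(C)(C)O1)OCC | intermediate
26 | S-ethyl 2-[2-[(E)-2-(2,2-dimethyl-4-oxo-4H-1,3-dioxin-6-yl)ethenyl]-7-methyl-6-(2-methyl-1,3-dioxolan-2-yl)-1,2,3,3a,5a,6,7,8,8a,8b-decahydro-as-indacen-3-yl]ethanethioate; core configuration as in 23 | CC1(OCCO1)[C@H]2[C@@H]3C=C[C@@H]4[C@@H](CC(=O)SCC)[C@H](/C=C/C5=CC(=O)OC(C)(C)O5)C[C@@H]4[C@H]3C[C@H]2C | intermediate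
27 | 2-[2-[(E)-2-(2,2-dimethyl-4-oxo-4H-1,3-dioxin-6-yl)ethenyl]-7-methyl-6-(2-methyl-1,3-dioxolan-2-yl)-1,2,3,3a,5a,6,7,8,8a,8b-decahydro-as-indacen-3-yl]acetaldehyde; core configuration as in 23 | CC1(OCCO1)[C@H]2[C@@H]3C=C[C@@H]4[C@@H](CC=O)[C@H](/C=C/C5=CC(=O)OC(C)(C)O5)C[C@@H]4[C@H]3C[C@H]2C | intermediate
28 | methyl N5-(tert-butoxycarbonyl)-L-ornithinate hydrochloride | COC(=O)[C@@H](N)CCCNC(=O)OC(C)(C)C.Cl | starting material
29 | methyl N5-(tert-butoxycarbonyl)-N2-(2,4-dimethoxybenzyl)-L-ornithinate | COC(=O)[C@@H](NCc1ccc(OC)cc1OC)CCCNC(=O)OC(C)(C)C | intermediate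
30 | methyl N2-(2,4-dimethoxybenzyl)-L-ornithinate dihydrochloride | COC(=O)[C@@H](NCc1ccc(OC)cc1OC)CCCN.Cl.Cl | intermediate
31 | (diphenoxyphosphoryl)acetic acid | OC(=O)CP(=O)(Oc1ccccc1)Oc1ccccc1 | starting material
32 | methyl N2-(2,4-dimethoxybenzyl)-N5-[2-(diphenoxyphosphoryl)acetyl]-L-ornithinate | COC(=O)[C@@H](NCc1ccc(OC)cc1OC)CCCNC(=O)CP(=O)(Oc1ccccc1)Oc1ccccc1 | intermediate
33 | methyl N2-(2,4-dimethoxybenzyl)-N5-[(Z)-4-(as-indacen-3-yl core of 27)but-2-enoyl]-L-ornithinate, with the E-dienyl dioxinone at C-2 of the core | CC1(OCCO1)[C@H]2[C@@H]3C=C[C@@H]4[C@@H](C/C=C\C(=O)NCCC[C@H](NCc5ccc(OC)cc5OC)C(=O)OC)[C@H](/C=C/C5=CC(=O)OC(C)(C)O5)C[C@@H]4[C@H]3C[C@H]2C | intermediate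
34 | acylketene from 33 (E-enoyl ketene, O=C=CH–C(=O)–CH=CH– on the core) | CC1(OCCO1)[C@H]2[C@@H]3C=C[C@@H]4[C@@H](C/C=C\C(=O)NCCC[C@H](NCc5ccc(OC)cc5OC)C(=O)OC)[C@H](/C=C/C(=O)C=C=O)C[C@@H]4[C@H]3C[C@H]2C | intermediate (not isolated)
35 | 17-membered macrocyclic β-ketoamide: N-(2,4-dimethoxybenzyl) lactam with methyl ester on the ornithine α-carbon, Z-enamide and E-enone in the ring, dioxolane on ring A | CC1(OCCO1)[C@H]2[C@@H]3C=C[C@@H]4[C@H]5C/C=C\C(=O)NCCC[C@@H](C(=O)OC)N(Cc6ccc(OC)cc6OC)C(=O)CC(=O)/C=C/[C@@H]5C[C@@H]4[C@H]3C[C@H]2C | intermediate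
36 | target carrying N-(2,4-dimethoxybenzyl) on the tetramic acid nitrogen and the acetyl group as its 1,3-dioxolane | CC1(OCCO1)[C@H]2[C@@H]3C=C[C@@H]4[C@H]5C/C=C\C(=O)NCCC[C@@H]6N(Cc7ccc(OC)cc7OC)C(=O)C(=C6O)C(=O)/C=C/[C@@H]5C[C@@H]4[C@H]3C[C@H]2C | intermediate
37 | CNP0320820.1: acetyl- and methyl-substituted trans,anti,cis-decahydro-as-indacene fused to a 16-membered Z-enamide/E-enoyl tetramic acid macrolactam | CC(=O)[C@H]1[C@@H]2C=C[C@@H]3[C@H]4C/C=C\C(=O)NCCC[C@@H]5NC(=O)C(=C5O)C(=O)/C=C/[C@@H]4C[C@@H]3[C@H]2C[C@H]1C | target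

**Step count and risks**

Total step count: 24 (steps 8–9, 15 and 18–20 prepare reagents 15, 25 and 32).
Longest linear sequence: 18 steps (1–7, 10–14, 16, 17, 21–24).

Steps most likely to fail:

1. Step 14. Hydride transfer may outrun ring closure, so that the saturated aldehyde accumulates because the enamine adds too slowly to the thioacrylate, or the closure may proceed with poor facial selectivity at the acceptor carbon. Fallback: the nucleophile is changed from a catalytic enamine to a preformed silyl enol ether. Setting out from 20, RhCl(PPh3)3-catalysed 1,4-hydrosilylation of the enal with Et3SiH should give the triethylsilyl enol ether F1, and a fluoride-triggered intramolecular Mukaiyama–Michael addition (tetrabutylammonium difluorotriphenylsilicate, THF, −78 °C) should close ring C and come back to the route at 23.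

2. Step 11. Metathesis in the presence of the conjugated trienyl thioester may suffer from sequestration of the ruthenium carbene by the polyene or from scrambling of the triene. Fallback: the enal carbons are put in place before the triene exists. Setting out from 9, cross-metathesis with 3,3-diethoxyprop-1-ene (same ruthenium catalyst) should give the hydroxy acetal F2; Dess–Martin oxidation gives the aldehyde F3; Wittig reaction with 11 gives the enal F4; Horner–Wadsworth–Emmons reaction with 15 gives the trienyl thioester acetal F5; its allylic acetal is cleaved with Et3SiOTf/2,6-lutidine and then water, coming back to the route at 18.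

3. Step 17. Over-reduction on palladium (hydrosilylation or hydrogenation of the dienyl dioxinone or of the ring alkene) or incomplete C–S cleavage may occur. Fallback: the order in which the two arms are elaborated is reversed, so that no conjugated unit is present when the thioester is reduced. Setting out from 23, acetalisation (HC(OMe)3, pyridinium p-toluenesulfonate, MeOH) should give the dimethyl acetal F6; (i-Bu)2AlH at −78 °C reduces the thioester to the aldehyde F7; the Z-selective olefination with 32 gives the enamide acetal F8; Et3SiOTf/2,6-lutidine and then water frees the aldehyde F9 while the dioxolane stays; olefination with 25 comes back to the route at 33.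

Further compounds
F1 | step 14 | S-ethyl (E)-3-[2-methyl-1-(2-methyl-1,3-dioxolan-2-yl)-4-[3-(triethylsilyloxy)prop-2-enyl]-2,3,3a,4,5,7a-hexahydro-1H-inden-5-yl]prop-2-enethioate | CC1(OCCO1)[C@H]2[C@@H]3C=C[C@H](/C=C/C(=O)SCC)[C@H](CC=CO[Si](CC)(CC)CC)[C@H]3C[C@H]2C
F2 | step 11 | (2R,3R,5E)-7,7-diethoxy-3-methyl-2-(2-methyl-1,3-dioxolan-2-yl)hept-5-en-1-ol | CC1(OCCO1)[C@H]([C@H](C)C/C=C/C(OCC)OCC)CO
F3 | step 11 | (2R,3R,5E)-7,7-diethoxy-3-methyl-2-(2-methyl-1,3-dioxolan-2-yl)hept-5-enal | CC1(OCCO1)[C@H]([C@H](C)C/C=C/C(OCC)OCC)C=O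
F4 | step 11 | (2E,4R,5R,7E)-9,9-diethoxy-5-methyl-4-(2-methyl-1,3-dioxolan-2-yl)nona-2,7-dienal | CC1(OCCO1)[C@H]([C@H](C)C/C=C/C(OCC)OCC)/C=C/C=O
F5 | step 11 | S-ethyl (2E,4E,6E,8R,9R,11E)-13,13-diethoxy-9-methyl-8-(2-methyl-1,3-dioxolan-2-yl)trideca-2,4,6,11-tetraenethioate | CC1(OCCO1)[C@H]([C@H](C)C/C=C/C(OCC)OCC)/C=C/C=C/C=C/C(=O)SCC
F6 | step 17 | S-ethyl 2-[2-(dimethoxymethyl)-7-methyl-6-(2-methyl-1,3-dioxolan-2-yl)-1,2,3,3a,5a,6,7,8,8a,8b-decahydro-as-indacen-3-yl]ethanethioate | CC1(OCCO1)[C@H]2[C@@H]3C=C[C@@H]4[C@@H](CC(=O)SCC)[C@H](C(OC)OC)C[C@@H]4[C@H]3C[C@H]2C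
F7 | step 17 | 2-[2-(dimethoxymethyl)-7-methyl-6-(2-methyl-1,3-dioxolan-2-yl)-1,2,3,3a,5a,6,7,8,8a,8b-decahydro-as-indacen-3-yl]acetaldehyde | CC1(OCCO1)[C@H]2[C@@H]3C=C[C@@H]4[C@@H](CC=O)[C@H](C(OC)OC)C[C@@H]4[C@H]3C[C@H]2C
F8 | step 17 | methyl N2-(2,4-dimethoxybenzyl)-N5-[(Z)-4-[2-(dimethoxymethyl)-7-methyl-6-(2-methyl-1,3-dioxolan-2-yl)-1,2,3,3a,5a,6,7,8,8a,8b-decahydro-as-indacen-3-yl]but-2-enoyl]-L-ornithinate | CC1(OCCO1)[C@H]2[C@@H]3C=C[C@@H]4[C@@H](C/C=C\C(=O)NCCC[C@H](NCc5ccc(OC)cc5OC)C(=O)OC)[C@H](C(OC)OC)C[C@@H]4[C@H]3C[C@H]2C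
F9 | step 17 | methyl N2-(2,4-dimethoxybenzyl)-N5-[(Z)-4-[2-formyl-7-methyl-6-(2-methyl-1,3-dioxolan-2-yl)-1,2,3,3a,5a,6,7,8,8a,8b-decahydro-as-indacen-3-yl]but-2-enoyl]-L-ornithinate | CC1(OCCO1)[C@H]2[C@@H]3C=C[C@@H]4[C@@H](C/C=C\C(=O)NCCC[C@H](NCc5ccc(OC)cc5OC)C(=O)OC)[C@H](C=O)C[C@@H]4[C@H]3C[C@H]2C
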